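The runs were generated by integration with made-up constants; scatter was added.

I began from the slowness of the second exchange, X + G to L + J, and read it in the ochre run, where both partners stand plainly in the readings.

common to all: J 0.0375 M

| run | D | G | remark | time |
|---|---|---|---|---|
| violet | 0.075 M | 0.11 M | run made earlier |  |
| ochre | 0.075 M | 0.17 M | run made earlier |  |
| grey | 0.11 M | 0.22 M | run made earlier |  |
| flask | 0.075 M | 0.220 M |  | 5.0 min |

| run | time / min | X / % | L / % |
|---|---|---|---|
| violet | 0.417 | 33.8 | 3.6 |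
| violet | 0.667 | 42.2 | 7.1 |
| violet | 1.00 | 46.7 | 11.1 |
| violet | 2.00 | 49.3 | 22.0 |
| violet | 3.00 | 47.1 | 29.4 |
| violet | 5.00 | 40.7 | 39.8 |
| ochre | 0.333 | 40.1 | 5.2 |
| ochre | 1.00 | 51.5 | 21.9 |
| ochre | 2.00 | 44.4 | 41.3 |
| ochre | 2.50 | 39.6 | 48.4 |
| ochre | 4.00 | 27.3 | 61.8 |
| ochre | 5.00 | 21.6 | 68.6 |
| grey | 1.00 | 50.7 | 27.5 |
| grey | 2.00 | 40.2 | 45.4 |
| grey | 3.00 | 30.4 | 56.4 |
| grey | 4.00 | 24.6 | 63.7 |
| grey | 5.00 | 20.2 | 68.9 |

(readings scatter by 0.3 percentage points)

- equivalents of G to D, everything else as given, that leave most X at 5.0 min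
- the amount of X then, in percent of the D charged
- the amount of X with the amounts as given

Between 1.00 min and 2.00 min of the ochre run, L rose from 21.9% to 41.3%. X averaged 48.0%. With each X holding one G and each L two, free G averaged 0.0866 M. L made per minute, per X and per free G, is my second-exchange constant:

κ = 4.67 M⁻¹ min⁻¹

Where no new X comes and cG is held steady, X falls as exp(−κ·cG·time), a pseudo-first-order loss. In the flask I counted from 1.00 min, taking as my estimate for X the 51.5% that ochre showed then. Unreacted D could add to that, so I took 72.5% as the top, assuming L at least as high as grey's. I took cG between 0.145 M and 0.0700 M.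

wide bracket: 3.43% to 19.6%

with cG at the middle, 0.108 M: 6.91% to 9.73%

The forecast gave 13% as charged and 45% at 1.15 equiv, holding that “Less G favours X at 5 min”. Its 13% lay inside my wide bracket but above the narrow one.

The flask gave 9.85%, just above my narrow bracket, and the best was 45.2% at 1.05 equiv. At 5.00 min, X was being made at 0.0128 of the rate at which it was used. From 27.9% at 2.50 min, with G falling from 47.0% to 40.2% of its charge, κ gives 9.13% at 5.00 min.

    D + G → J + X (k = 0.220 M⁻¹ s⁻¹)
    X + G → J + L (k = 0.0770 M⁻¹ s⁻¹)
    2 D → E (k = 0.0450 M⁻¹ s⁻¹)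

Read at 20 min, the same flask, counted on from its 9.85% at 5.00 min, gets from κ 0.0202% with G held at its 5.00 min level and 0.0731% with cG at 0.0700 M. The computed result is 0.0333%.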